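**Retrosynthetic overview** (ring A = oxepane, ring B = cyclohexane, ring C = cycloheptane, ring D = cyclopentane)
1. Last events: fluoride desilylation, and before it equatorial MeLi addition to a ring-B ketone (sets the axial tertiary alcohol).
2. The exocyclic C=CH–CH2 link is cut between the allylic CH2 and ring B: decarboxylative allylation of a ring-A/B acylketene (stored as a dioxinone) with a ring-C/D tertiary vinyl carbinol.
3. Rings A then B come from one epoxonium cascade of an (R,R,R)-diepoxide: the ring-A C–O bond forms first, then a dioxinone carbon closes ring B (key step).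
4. Ring D comes from (S)-linalool by ring-closing metathesis; an Ireland–Claisen shift sets the CMe2-bearing stereocentre; ring C is closed by a vinyl sulfone Michael/epoxide-opening annulation that also places the ring-D tertiary C–O.
5. Order of ring formation: D, C (east); A, B (west); union; ring-B carbinol last.

Assumption: (S)-(+)-linalool (coriander-oil linalool) of high ee is bought; any shortfall in ee is corrected by crystallising the Claisen acid as a chiral amine salt.

**Route**

Step 1
Reactants: 1 (S)-(+)-linalool [(3S)-3,7-dimethylocta-1,6-dien-3-ol]; 2 2-methylpropanoyl chloride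
Product: 4 (1S)-1-methylcyclopent-2-en-1-yl 2-methylpropanoate, via (1S)-1-methylcyclopent-2-en-1-ol 3 (not isolated)
Conditions: second-generation Grubbs catalyst RuCl2(=CHPh)(PCy3)(H2IMes) (0.2 mol %), neat, 40 °C; then THF, n-BuLi, −78 °C; 2, −78 → 0 °C
Reagents that add atoms: none
Why: Ring-closing metathesis of the 1,6-diene (isobutene leaves, the carbinol centre is untouched) followed by O-acylation of the lithium alkoxide in the same flask, which avoids isolating the volatile, acid-labile tertiary allylic alcohol.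

Step 2
Reactants: 4 (1S)-1-methylcyclopent-2-en-1-yl 2-methylpropanoate
Product: 7 2-methyl-2-[(1R)-3-methylcyclopent-2-en-1-yl]propanoic acid, via trimethylsilyl ketene acetal 5 (not isolated), via trimethylsilyl ester 6 (not isolated)
Conditions: LiN(iPr)2, THF, −78 °C; Me3SiCl, −78 → 60 °C; 1 M HCl
Reagents that add atoms: none
Why: Ireland–Claisen rearrangement: the tetrasubstituted silyl ketene acetal (no E/Z issue) shifts suprafacially through a boat-like transition state, so the C–O stereocentre is traded with full 1,3-chirality transfer for the new ring stereocentre (R) that carries the quaternary CMe2 group.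

Step 3
Reactants: 7 2-methyl-2-[(1R)-3-methylcyclopent-2-en-1-yl]propanoic acid
Product: 8 3-methyl-3-[(1R)-3-methylcyclopent-2-en-1-yl]butan-2-one
Conditions: MeLi (2.5 equiv), Et2O, 0 → 25 °C; aq. NH4Cl
Reagents that add atoms: methyllithium, [Li]C
Why: Addition of MeLi to the lithium carboxylate gives a dilithium gem-diolate that releases the methyl ketone only on work-up, and the neopentyl position blocks over-addition (carboxylic acid to ketone with an organolithium).

Step 4
Reactants: 8 3-methyl-3-[(1R)-3-methylcyclopent-2-en-1-yl]butan-2-one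
Product: 9 3-methyl-3-[(1S,2S,5R)-5-methyl-6-oxabicyclo[3.1.0]hexan-2-yl]butan-2-one
Conditions: mCPBA, NaHCO3, CH2Cl2, 0 °C
Reagents that add atoms: 3-chloroperoxybenzoic acid, OOC(=O)c1cccc(Cl)c1
Why: Prilezhaev epoxidation of the only alkene from the ring face opposite the bulky tertiary-alkyl substituent, which sets the future ring-D C–O stereocentre and the trans relation between oxygen and side chain.

Step 5
Reactants: 9 3-methyl-3-[(1S,2S,5R)-5-methyl-6-oxabicyclo[3.1.0]hexan-2-yl]butan-2-one; 10 phenyl vinyl sulfone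
Product: 13 (1R,3aR,8aR)-1,4,4-trimethyl-8-(phenylsulfonyl)-1-[(triethylsilyl)oxy]octahydroazulen-5(1H)-one (C8 epimers), via keto sulfone 11 (not isolated), via bis(triethylsilyl) enol ether 12 (not isolated)
Conditions: LiN(iPr)2 (1.05 equiv), THF, −78 °C; 10, −78 °C; LiN(iPr)2 (1.2 equiv), DMPU, −78 → 25 °C; Et3SiOTf (2.5 equiv), −78 °C; 0.5 M HCl work-up
Reagents that add atoms: triethylsilyl trifluoromethanesulfonate, CC[Si](CC)(CC)OS(=O)(=O)C(F)(F)F
Why: Michael addition of the only possible ketone enolate to the vinyl sulfone, after which the α-sulfonyl carbanion of the dianion opens the epoxide at its secondary carbon in a 7-exo-tet SN2 step (Michael-initiated ring closure), the tether forcing the cis ring fusion and inversion placing the new C–C bond trans to the tertiary alkoxide, which is capped as its triethylsilyl ether while the enol silyl ether is hydrolysed on work-up.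

Step 6
Reactants: 13 (1R,3aR,8aR)-1,4,4-trimethyl-8-(phenylsulfonyl)-1-[(triethylsilyl)oxy]octahydroazulen-5(1H)-one
Product: 14 (1R,3aR,8aR)-1,4,4-trimethyl-1-[(triethylsilyl)oxy]octahydroazulen-5(1H)-one
Conditions: Mg, MeOH, 50 °C
Reagents that add atoms: none
Why: Reductive desulfonylation by electron transfer from Mg in MeOH cleaves the C–S bond and protonates the carbanion, leaving the hindered ketone, the silyl ether and all stereocentres untouched.

Step 7
Reactants: 14 (1R,3aR,8aR)-1,4,4-trimethyl-1-[(triethylsilyl)oxy]octahydroazulen-5(1H)-one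
Product: 15 (1R,3aR,6R,8aR)-1,4,4,6-tetramethyl-1-[(triethylsilyl)oxy]octahydroazulen-5(1H)-one
Conditions: LiN(iPr)2 (1.1 equiv), THF, −78 °C; MeI, −78 → −40 °C
Reagents that add atoms: iodomethane, CI
Why: Kinetic enolate alkylation of the single possible enolate, with MeI expected to approach from the convex face of the cis-fused bicycle (the face of the two ring-fusion hydrogens), which would set the ring-C methyl stereocentre (R); the facial bias is modest and is the least certain stereochemical call in the route.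

Step 8
Reactants: 15 (1R,3aR,6R,8aR)-1,4,4,6-tetramethyl-1-[(triethylsilyl)oxy]octahydroazulen-5(1H)-one
Product: 16 (1R,3aR,6R,8aR)-5-ethenyl-1,4,4,6-tetramethyl-1-[(triethylsilyl)oxy]decahydroazulen-5-ol (C5 epimers)
Conditions: CH2=CHMgBr, CeCl3, THF, −78 → 0 °C
Reagents that add atoms: vinylmagnesium bromide, C=C[Mg]Br
Why: Organocerium (Imamoto) 1,2-addition overcomes enolisation of the doubly α-branched ketone; the new carbinol centre (either epimer) is erased in step 12.

Step 9
Reactants: 17 2,2,6-trimethyl-4H-1,3-dioxin-4-one; 18 geranyl bromide [(2E)-1-bromo-3,7-dimethylocta-2,6-diene]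
Product: 19 6-[(3E)-4,8-dimethylnona-3,7-dien-1-yl]-2,2-dimethyl-4H-1,3-dioxin-4-one
Conditions: LiN(iPr)2, THF–DMPU, −78 °C; 18, −78 → −20 °C
Reagents that add atoms: none
Why: γ-Alkylation of the lithium dienolate of the dioxinone (vinylogous enolate alkylation) by the allylic bromide installs the E-configured diene chain on a masked β-keto acid.

Step 10
Reactants: 19 6-[(3E)-4,8-dimethylnona-3,7-dien-1-yl]-2,2-dimethyl-4H-1,3-dioxin-4-one
Product: 20 6-{2-[(2R,3R)-3-{2-[(2R)-3,3-dimethyloxiran-2-yl]ethyl}-3-methyloxiran-2-yl]ethyl}-2,2-dimethyl-4H-1,3-dioxin-4-one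
Conditions: D-fructose-derived Shi ketone (1,2:4,5-di-O-isopropylidene-β-D-erythro-2,3-hexodiulo-2,6-pyranose, 60 mol %), KHSO5 (as 2KHSO5·KHSO4·K2SO4), K2CO3, Bu4NHSO4, MeCN–CH2(OMe)2–aq. Na2B4O7 (pH 10.5), 0 °C
Reagents that add atoms: potassium peroxymonosulfate, [K+].[O-]S(=O)(=O)OO
Why: Shi asymmetric epoxidation: the chiral dioxirane epoxidises both electron-rich trisubstituted alkenes through spiro transition states to give the (R,R) and (R) epoxides (three C–O stereocentres), while the electron-poor dioxinone C=C is left alone.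

Step 11
Reactants: 20 6-{2-[(2R,3R)-3-{2-[(2R)-3,3-dimethyloxiran-2-yl]ethyl}-3-methyloxiran-2-yl]ethyl}-2,2-dimethyl-4H-1,3-dioxin-4-one
Product: 21 ring-A/B tricyclic dioxinone tert-butyldimethylsilyl ether
Conditions: t-BuMe2SiOTf (1.1 equiv), 2,6-di-tert-butyl-4-methylpyridine (1.5 equiv), CH2Cl2, −78 °C
Reagents that add atoms: tert-butyldimethylsilyl trifluoromethanesulfonate, CC(C)(C)[Si](C)(C)OS(=O)(=O)C(F)(F)F
Why: Proposed new method: the silyl triflate activates the terminal epoxide, the neighbouring epoxide oxygen attacks its tertiary carbon (this makes the ring-A C–O bond and a bicyclic epoxonium ion), and C5 of the dioxinone, a regiochemically locked β-keto ester enol equivalent, opens the epoxonium ion at its tertiary carbon with inversion through a chair transition state before the hindered pyridine removes H5 to restore the dioxinone, so rings A and B, the trans ring fusion and the angular quaternary centre arise in one step with both epoxide C–O stereocentres retained; the closest known reactions are enol-silane- and allylsilane-terminated epoxonium (oxa/carbacyclisation) cascades of polyepoxides and Prins cyclisations terminated by a dioxinone.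

Step 12
Reactants: 21 ring-A/B tricyclic dioxinone tert-butyldimethylsilyl ether; 16 (1R,3aR,6R,8aR)-5-ethenyl-1,4,4,6-tetramethyl-1-[(triethylsilyl)oxy]decahydroazulen-5-ol
Product: 24 ring-B ketone bis-silyl ether (E alkene), via acylketene 22 (not isolated), via tertiary allylic β-keto ester 23 (not isolated)
Conditions: PhMe, 110 °C; then Pd(PPh3)4 (5 mol %), 25 → 50 °C; then DBU (20 mol %), 25 °C
Reagents that add atoms: none
Why: Thermal retro-[4+2] of the dioxinone gives an acylketene that acylates the hindered tertiary allylic alcohol, Pd-catalysed decarboxylative allylation (Tsuji–Trost/Carroll type) then forms the C–C bond at the unsubstituted allyl terminus with the CMe2 arm syn in the π-allyl complex (E alkene), and DBU equilibrates the new ring-B stereocentre to the equatorial side chain (R).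

Step 13
Reactants: 24 ring-B ketone bis-silyl ether
Product: 25 bis-silyl ether of the target
Conditions: MeLi, CeCl3, THF, −78 °C
Reagents that add atoms: methyllithium, [Li]C
Why: Organocerium methyl addition to the ketone from the equatorial direction, because the axial face is shielded by the 1,3-diaxial angular methyl group, gives the axial tertiary alcohol (S).

Step 14
Reactants: 25 bis-silyl ether of the target
Product: 26 CNP0167890.2 (target)
Conditions: Bu4NF, THF, 60 °C
Reagents that add atoms: none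
Why: Fluoride-mediated cleavage of both silyl ethers (Si–F bond formation) touches no stereocentre and gives the triol.

**Compound list**

1 | (S)-(+)-linalool, (3S)-3,7-dimethylocta-1,6-dien-3-ol | C=C[C@@](C)(O)CCC=C(C)C | starting material
2 | 2-methylpropanoyl chloride | CC(C)C(Cl)=O | starting material
3 | (1S)-1-methylcyclopent-2-en-1-ol (not isolated) | C[C@@]1(O)C=CCC1 | intermediate
4 | (1S)-1-methylcyclopent-2-en-1-yl 2-methylpropanoate | CC(C)C(=O)O[C@]1(C)C=CCC1 | intermediate
5 | trimethylsilyl ketene acetal of 4 (not isolated) | CC(C)=C(O[Si](C)(C)C)O[C@]1(C)C=CCC1 | intermediate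
6 | trimethylsilyl 2-methyl-2-[(1R)-3-methylcyclopent-2-en-1-yl]propanoate (not isolated) | CC1=C[C@@H](CC1)C(C)(C)C(=O)O[Si](C)(C)C | intermediate
7 | 2-methyl-2-[(1R)-3-methylcyclopent-2-en-1-yl]propanoic acid | CC1=C[C@@H](CC1)C(C)(C)C(O)=O | intermediate
8 | 3-methyl-3-[(1R)-3-methylcyclopent-2-en-1-yl]butan-2-one | CC1=C[C@@H](CC1)C(C)(C)C(C)=O | intermediate
9 | 3-methyl-3-[(1S,2S,5R)-5-methyl-6-oxabicyclo[3.1.0]hexan-2-yl]butan-2-one (epoxide trans to the side chain) | CC(=O)C(C)(C)[C@@H]1CC[C@@]2(C)O[C@@H]12 | intermediate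
10 | phenyl vinyl sulfone | C=CS(=O)(=O)c1ccccc1 | starting material
11 | 5-methyl-5-[(1S,2S,5R)-5-methyl-6-oxabicyclo[3.1.0]hexan-2-yl]-1-(phenylsulfonyl)hexan-3-one (formed as its lithium carbanion, not isolated) | O=C(CCCS(=O)(=O)c1ccccc1)C(C)(C)[C@@H]1CC[C@@]2(C)O[C@@H]12 | intermediate
12 | cis-fused bicyclic sulfone as triethylsilyl enol ether and tertiary triethylsilyl ether (not isolated) | CC[Si](CC)(CC)OC1=CCC(S(=O)(=O)c2ccccc2)[C@@H]2[C@@H](CC[C@@]2(C)O[Si](CC)(CC)CC)C1(C)C | intermediate
13 | (1R,3aR,8aR)-1,4,4-trimethyl-8-(phenylsulfonyl)-1-[(triethylsilyl)oxy]octahydroazulen-5(1H)-one (C8 epimers) | O=C1CCC(S(=O)(=O)c2ccccc2)[C@@H]2[C@@H](CC[C@@]2(C)O[Si](CC)(CC)CC)C1(C)C | intermediate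
14 | (1R,3aR,8aR)-1,4,4-trimethyl-1-[(triethylsilyl)oxy]octahydroazulen-5(1H)-one | O=C1CCC[C@@H]2[C@@H](CC[C@@]2(C)O[Si](CC)(CC)CC)C1(C)C | intermediate
15 | (1R,3aR,6R,8aR)-1,4,4,6-tetramethyl-1-[(triethylsilyl)oxy]octahydroazulen-5(1H)-one | C[C@@H]1CC[C@@H]2[C@@H](CC[C@@]2(C)O[Si](CC)(CC)CC)C(C)(C)C1=O | intermediate
16 | (1R,3aR,6R,8aR)-5-ethenyl-1,4,4,6-tetramethyl-1-[(triethylsilyl)oxy]decahydroazulen-5-ol (C5 epimers, centre left undefined) | C[C@@H]1CC[C@@H]2[C@@H](CC[C@@]2(C)O[Si](CC)(CC)CC)C(C)(C)C1(O)C=C | intermediate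
17 | 2,2,6-trimethyl-4H-1,3-dioxin-4-one | CC1=CC(=O)OC(C)(C)O1 | starting material
18 | geranyl bromide, (2E)-1-bromo-3,7-dimethylocta-2,6-diene | CC(C)=CCC/C(C)=C/CBr | starting material
19 | 6-[(3E)-4,8-dimethylnona-3,7-dien-1-yl]-2,2-dimethyl-4H-1,3-dioxin-4-one | CC(C)=CCC/C(C)=C/CCC1=CC(=O)OC(C)(C)O1 | intermediate
20 | 6-{2-[(2R,3R)-3-{2-[(2R)-3,3-dimethyloxiran-2-yl]ethyl}-3-methyloxiran-2-yl]ethyl}-2,2-dimethyl-4H-1,3-dioxin-4-one | CC1(C)O[C@@H]1CC[C@@]1(C)O[C@@H]1CCC1=CC(=O)OC(C)(C)O1 | intermediate
21 | tricycle: trans-fused oxepane (ring A) and cyclohexene (ring B) whose C=C is C5=C6 of a 2,2-dimethyl-1,3-dioxin-4-one (lactone carbonyl on the carbon next to the angular methyl carbon); ring A has gem-dimethyl next to O and an (R)-OSiMe2t-Bu carbinol; angular methyl carbon R; O-bearing ring-fusion CH R | CC1(C)O[C@@H]2CCC3=C(C(=O)OC(C)(C)O3)[C@@]2(C)CC[C@H]1O[Si](C)(C)C(C)(C)C | intermediate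
22 | ring-A/B α-oxo ketene from 21 by loss of acetone (not isolated) | CC1(C)O[C@@H]2CCC(=O)C(=C=O)[C@@]2(C)CC[C@H]1O[Si](C)(C)C(C)(C)C | intermediate
23 | ester of the ring-B 2-oxo-1-carboxylic acid with carbinol 16 (tertiary allylic β-keto ester, α-carbon and carbinol carbon undefined, not isolated) | CC1(C)O[C@@H]2CCC(=O)C(C(=O)OC3(C=C)[C@H](C)CC[C@@H]4[C@@H](CC[C@@]4(C)O[Si](CC)(CC)CC)C3(C)C)[C@@]2(C)CC[C@H]1O[Si](C)(C)C(C)(C)C | intermediate
24 | target skeleton with ring-B C=O in place of the C(CH3)OH group, ring-A OH as tert-butyldimethylsilyl ether, ring-D OH as triethylsilyl ether, E alkene | C[C@@H]1CC[C@@H]2[C@@H](CC[C@@]2(C)O[Si](CC)(CC)CC)C(C)(C)/C1=C/C[C@@H]1[C@@]2(C)CC[C@@H](O[Si](C)(C)C(C)(C)C)C(C)(C)O[C@@H]2CCC1=O | intermediate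
25 | target with ring-A OH as tert-butyldimethylsilyl ether and ring-D OH as triethylsilyl ether | C[C@@H]1CC[C@@H]2[C@@H](CC[C@@]2(C)O[Si](CC)(CC)CC)C(C)(C)/C1=C/C[C@@H]1[C@@]2(C)CC[C@@H](O[Si](C)(C)C(C)(C)C)C(C)(C)O[C@@H]2CC[C@]1(C)O | intermediate
26 | CNP0167890.2 | C[C@@H]1CC[C@@H]2[C@@H](CC[C@@]2(C)O)C(C)(C)/C1=C/C[C@@H]1[C@@]2(C)CC[C@@H](O)C(C)(C)O[C@@H]2CC[C@]1(C)O | target

**Step count and risk**

Total: 14 steps. Longest linear sequence: 11 steps (steps 1–8, then 12–14); steps 9–11 form the second branch.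

Most likely to fail:

Step 11 (the proposed new cascade). The dioxinone may be too weak a π-nucleophile, so the epoxonium ion could be trapped by triflate or the internal epoxide could be opened first.

Step 5 (Michael/epoxide-opening annulation). The ketone enolate of the dianion may attack the epoxide itself (5-exo) or quench the sulfonyl carbanion. The fallback sets out from 9 and returns at 14; it ties the enolate up as a non-nucleophilic β-keto sulfone anion. LiN(iPr)2 (2.1 equiv) and PhSO2F (THF, −78 °C) give β-keto sulfone F1. Compound 10 with DBU (10 mol %, MeCN, 25 °C) gives the Michael adduct, bis-sulfone F2. NaH (1 equiv) then n-BuLi (1.1 equiv; THF, −78 → 25 °C) form a dianion whose only reactive carbon, the terminal α-sulfonyl carbanion, opens the epoxide; Et3SiOTf caps the alkoxide to give bicyclic bis-sulfone F3. Mg in MeOH (50 °C) removes both sulfonyl groups and gives 14.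

Step 12 (acylketene capture and decarboxylative allylation). The acylketene may not be captured by the very hindered carbinol, or the tertiary ester may eliminate. The fallback sets out from 21 and 16 and returns at 24. Heating 21 with MeOH (PhMe, 110 °C) gives methyl β-keto ester F4. Pd(PPh3)4 (5 mol %) with Et3B (THF, 50 °C) ionises 16 directly and the β-keto ester is C-allylated at the CH2 terminus (Tsuji–Trost allylation with an allylic alcohol) to give quaternary β-keto ester F5. LiCl in wet DMSO (140 °C, Krapcho dealkoxycarbonylation) followed by DBU gives 24.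

Further compounds
F1 | step 5 | 3-methyl-3-[(1S,2S,5R)-5-methyl-6-oxabicyclo[3.1.0]hexan-2-yl]-1-(phenylsulfonyl)butan-2-one | O=C(CS(=O)(=O)c1ccccc1)C(C)(C)[C@@H]1CC[C@@]2(C)O[C@@H]12
F2 | step 5 | 5-methyl-5-[(1S,2S,5R)-5-methyl-6-oxabicyclo[3.1.0]hexan-2-yl]-1,3-bis(phenylsulfonyl)hexan-4-one (C3 epimers) | O=C(C(CCS(=O)(=O)c1ccccc1)S(=O)(=O)c1ccccc1)C(C)(C)[C@@H]1CC[C@@]2(C)O[C@@H]12
F3 | step 5 | (1R,3aR,8aR)-1,4,4-trimethyl-6,8-bis(phenylsulfonyl)-1-[(triethylsilyl)oxy]octahydroazulen-5(1H)-one (C6 and C8 epimers) | O=C1C(S(=O)(=O)c2ccccc2)CC(S(=O)(=O)c2ccccc2)[C@@H]2[C@@H](CC[C@@]2(C)O[Si](CC)(CC)CC)C1(C)C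
F4 | step 12 | methyl ester of the ring-B 2-oxo-1-carboxylic acid (ring-A OSiMe2t-Bu, α-carbon undefined) | CC1(C)O[C@@H]2CCC(=O)C(C(=O)OC)[C@@]2(C)CC[C@H]1O[Si](C)(C)C(C)(C)C
F5 | step 12 | F4 C-allylated at the α-carbon by the (E)-2-(hydroazulenylidene)ethyl group of 16 (quaternary α-carbon undefined) | CC1(C)O[C@@H]2CCC(=O)C(C/C=C3\[C@H](C)CC[C@@H]4[C@@H](CC[C@@]4(C)O[Si](CC)(CC)CC)C3(C)C)(C(=O)OC)[C@@]2(C)CC[C@H]1O[Si](C)(C)C(C)(C)C
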